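**Plan**

- Retrosynthesis cuts, in this order: the two bonds of the bridging CH2 (arene C7–CH2 and CH2–C3 of the pyranone); the dihydrofuran ring at C3a–C3 and O1–C2, which releases isoprene; the aryl–Br helper bond; the aryl–C(=O) bond. The pyranone is cut at its lactone O1–C2 bond and at C5–C6.
- Forward: phloroglucinol is acylated and mono-brominated, then the dihydrofuran ring is annulated onto the finished acylphloroglucinol with isoprene. The 4-hydroxy-2-pyranone ring is made separately (chain by dianion acylation, ring by lactonisation) and joined last through one CH2 at the only aromatic C–H left (C7).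
- Enabling feature: arene carbons C3a and C7a carry the ring CH2 and the ring oxygen side by side (an ortho-halophenol in disguise), and C3–C2 plus the isopropenyl group on C2 is an unbroken isoprene skeleton. An aryl–palladium adding at C3 therefore leaves a π-allyl over C2 and the isopropenyl carbons, which O1 captures at C2.
- Stereochemistry: the side-chain (R) centre is bought in with (R)-2-methylbutanoic acid; C2 (R) of the dihydrofuran is set by the chiral ligand on palladium in the C–O bond-forming event.

Key step: step 3

Assumption: (R)-2-methylbutanoic acid is bought as the single enantiomer, and the hand of the chiral ligand in step 3 (and in its fallback) is the one that leads to 2R, to be fixed on the model pair 2-bromophenol/isoprene.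

**Route**

Step 1
Reactants: 1 phloroglucinol (benzene-1,3,5-triol); 2 (R)-2-methylbutanoic acid
Product: 4 (2R)-2-methyl-1-(2,4,6-trihydroxyphenyl)butan-1-one, via (R)-2-methylbutanoyl chloride 3 (not isolated)
Conditions: 2, (COCl)2, cat. DMF, CH2Cl2, 0 °C to rt; then 1, AlCl3 (3.5 equiv), CH2Cl2/PhNO2, 0 °C to rt; ice/1 M HCl
Reagents that add atoms: none
Why: Friedel–Crafts C-acylation of the symmetric, triply activated arene can give only one regioisomer and should stop at mono-acylation because the aryl ketone–AlCl3 chelate deactivates the ring; the α-stereocentre is carried in from 2 and should be kept by working at or below room temperature.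

Step 2
Reactants: 4 (2R)-2-methyl-1-(2,4,6-trihydroxyphenyl)butan-1-one
Product: 5 (2R)-1-(3-bromo-2,4,6-trihydroxyphenyl)-2-methylbutan-1-one
Conditions: NBS (1.0 equiv), THF, −78 °C to −20 °C, dark
Reagents that add atoms: N-bromosuccinimide, O=C1CCC(=O)N1Br
Why: Electrophilic aromatic bromination with one equivalent of NBS at low temperature; positions 3 and 5 are equivalent so only one mono-bromide can form, the first bromine slows the second substitution, and the ring is far more reactive than the ketone α-position.

Step 3
Reactants: 5 (2R)-1-(3-bromo-2,4,6-trihydroxyphenyl)-2-methylbutan-1-one; 6 isoprene (2-methylbuta-1,3-diene)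
Product: 7 (2R)-1-[(2R)-4,6-dihydroxy-2-(prop-1-en-2-yl)-2,3-dihydro-1-benzofuran-5-yl]-2-methylbutan-1-one
Conditions: Pd2(dba)3·CHCl3 (5 mol %), chiral sulfinamide monophosphine ligand of the TY-Phos type (12 mol %), NaOPh (1.1 equiv), 6 (5 equiv), 1,4-dioxane, 70 °C, sealed tube
Reagents that add atoms: none
Why: Zerovalent palladium inserts into the C–Br bond of the phenoxide of 5, the aryl group migrates to the unsubstituted CH2 terminus of the vinyl end of isoprene to give a π-allyl complex of divalent palladium that spans the future C2 and the two isopropenyl carbons, and the neighbouring phenoxide oxygen then attacks the internal allyl terminus to form O1–C2 and return zerovalent palladium. The closest known reaction type is the Larock heteroannulation of 1,3-dienes with ortho-halophenols in its enantioselective Heck/Tsuji–Trost form, which is established for ortho-bromophenols and isoprene. The dihydrofuran ring closes in the 5-exo mode at the allyl carbon next to the benzylic CH2, since attack at the far CH2 terminus would require a seven-membered ring. C2 is set by the catalyst: the allyl complex exchanges its faces by π–σ–π slippage through the unsubstituted CH2 terminus faster than it closes, so the chiral ligand on palladium decides which face the oxygen attacks and the remote (R) centre of the acyl chain has no influence. Two regiochemical choices are needed and both should be secured by the substrate: the aryl group adds to the monosubstituted double bond of isoprene and not to the 1,1-disubstituted one for steric reasons, and the ring closes through the hydroxyl para to the ketone because it is the most acidic and the only one ionised by 1.1 equiv of NaOPh, whereas the hydroxyl between the ketone and the new chain is a weaker acid and is shielded by the branched acyl group. The base is far too weak to enolise the ketone, so the side-chain stereocentre should survive.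

Step 4
Reactants: 8 methyl 3-oxopentanoate; 9 N-methoxy-N-methylpropanamide
Product: 10 methyl 4-methyl-3,5-dioxoheptanoate
Conditions: 8, NaH (1.1 equiv), THF, 0 °C; n-BuLi (1.05 equiv), 0 °C; 9 (1.0 equiv), −78 °C to 0 °C; 1 M HCl
Reagents that add atoms: none
Why: γ-Acylation of a β-keto ester dianion (Weiler dianion chemistry), which reacts at the more basic γ-carbon, with a Weinreb amide whose stable tetrahedral chelate prevents over-addition and proton transfer; the new centre at C4 is enolisable and ends as an sp2 ring carbon, so it needs no control.

Step 5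
Reactants: 10 methyl 4-methyl-3,5-dioxoheptanoate
Product: 11 6-ethyl-4-hydroxy-5-methyl-2H-pyran-2-one
Conditions: DBU (1.5 equiv), toluene, 110 °C; then 1 M HCl
Reagents that add atoms: none
Why: Base-mediated enol-lactonisation of a 3,5-dioxo ester (acyl substitution of the methyl ester by the C5 enolate oxygen), the standard route to 4-hydroxy-2-pyranones, driven by loss of methanol and tautomerisation to the aromatic hydroxypyranone.

Step 6
Reactants: 7 (2R)-1-[(2R)-4,6-dihydroxy-2-(prop-1-en-2-yl)-2,3-dihydro-1-benzofuran-5-yl]-2-methylbutan-1-one; 11 6-ethyl-4-hydroxy-5-methyl-2H-pyran-2-one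
Product: 14 6-ethyl-4-hydroxy-3-({(2R)-4,6-dihydroxy-5-[(2R)-2-methylbutanoyl]-2-(prop-1-en-2-yl)-2,3-dihydro-1-benzofuran-7-yl}methyl)-5-methyl-2H-pyran-2-one, via 3-[(dimethylamino)methyl]pyranone Mannich base 12 (not isolated), via 3-methylidenepyran-2,4-dione 13 (not isolated)
Conditions: 11, Eschenmoser's salt (1.05 equiv), MeCN, rt; then 7 (1.0 equiv), 50 °C
Reagents that add atoms: Eschenmoser's salt (N,N-dimethylmethyleneiminium iodide), C=[N+](C)C.[I-]
Why: Mannich reaction of the pyranone at C3, loss of dimethylamine to the 3-methylidene-pyran-2,4-dione (a Michael acceptor of the ortho-quinone-methide kind) and conjugate addition by C7 of 7, the only unsubstituted aromatic carbon left, followed by re-aromatisation; no stereocentre is formed and the near-neutral conditions should leave the isopropenyl group, the allylic aryl ether and both stereocentres alone.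

**Compound list**

1 | phloroglucinol (benzene-1,3,5-triol) | Oc1cc(O)cc(O)c1 | starting material
2 | (R)-2-methylbutanoic acid | CC[C@@H](C)C(=O)O | starting material
3 | (R)-2-methylbutanoyl chloride | CC[C@@H](C)C(=O)Cl | intermediate
4 | (2R)-2-methyl-1-(2,4,6-trihydroxyphenyl)butan-1-one | CC[C@@H](C)C(=O)c1c(O)cc(O)cc1O | intermediate
5 | (2R)-1-(3-bromo-2,4,6-trihydroxyphenyl)-2-methylbutan-1-one | CC[C@@H](C)C(=O)c1c(O)cc(O)c(Br)c1O | intermediate
6 | isoprene (2-methylbuta-1,3-diene) | C=CC(C)=C | starting material
7 | (2R)-1-[(2R)-4,6-dihydroxy-2-(prop-1-en-2-yl)-2,3-dihydro-1-benzofuran-5-yl]-2-methylbutan-1-one | C=C(C)[C@H]1Cc2c(O)c(C(=O)[C@H](C)CC)c(O)cc2O1 | intermediate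
8 | methyl 3-oxopentanoate | CCC(=O)CC(=O)OC | starting material
9 | N-methoxy-N-methylpropanamide | CCC(=O)N(C)OC | starting material
10 | methyl 4-methyl-3,5-dioxoheptanoate | CCC(=O)C(C)C(=O)CC(=O)OC | intermediate
11 | 6-ethyl-4-hydroxy-5-methyl-2H-pyran-2-one | CCc1oc(=O)cc(O)c1C | intermediate
12 | 3-[(dimethylamino)methyl]-6-ethyl-4-hydroxy-5-methyl-2H-pyran-2-one | CCc1oc(=O)c(CN(C)C)c(O)c1C | intermediate
13 | 6-ethyl-5-methyl-3-methylidene-2H-pyran-2,4(3H)-dione | CCC1=C(C)C(=O)C(=C)C(=O)O1 | intermediate
14 | 6-ethyl-4-hydroxy-3-({(2R)-4,6-dihydroxy-5-[(2R)-2-methylbutanoyl]-2-(prop-1-en-2-yl)-2,3-dihydro-1-benzofuran-7-yl}methyl)-5-methyl-2H-pyran-2-one | C=C(C)[C@H]1Cc2c(O)c(C(=O)[C@H](C)CC)c(O)c(Cc3c(O)c(C)c(CC)oc3=O)c2O1 | target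

**Step count and risks**

Total steps: 6. Longest linear sequence: 4 steps (steps 1, 2, 3 and 6); the pyranone branch (steps 4 and 5) joins at step 6.

Step 3. What may go wrong: the electron-rich, doubly ortho-oxygenated C–Br bond may add slowly to zerovalent palladium, the β-hydroxy aryl ketone may sequester the metal, the ring may close in part through the wrong hydroxyl, and re-ionisation of the allylic aryl ether in the product may erode the enantiomeric purity at C2. The fallback sets out from 4 and needs no aryl halide and no Heck event. Palladium-catalysed C-allylation of 4 (allyl methyl carbonate, Pd(PPh3)4, THF) should give (2R)-2-methyl-1-[2,4,6-trihydroxy-3-(prop-2-en-1-yl)phenyl]butan-1-one F1. Cross-metathesis of F1 with 2-methylallyl methyl carbonate (second-generation Hoveyda–Grubbs catalyst, CH2Cl2, 40 °C) should give methyl (2E)-2-methyl-4-{2,4,6-trihydroxy-3-[(2R)-2-methylbutanoyl]phenyl}but-2-en-1-yl carbonate F2. Intramolecular asymmetric Tsuji–Trost etherification of F2 (Pd2(dba)3·CHCl3, DACH-phenyl Trost ligand, AcOH, CH2Cl2, rt), a closure well known for 2-isopropenyl-2,3-dihydrobenzofurans, forms the same O1–C2 bond under buffered conditions and comes back to the route at 7.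

Step 2. What may go wrong: over-bromination to the 3,5-dibromide and oxidative dearomatisation of the very electron-rich ring, so that the mono-bromide cannot be obtained cleanly. The fallback sets out from 4 and changes the order of events so that only one aromatic position is left when the halogen is introduced. Compound 4 (in excess, the surplus to be recovered) is coupled with 11 and Eschenmoser's salt under the step 6 conditions to give 6-ethyl-4-hydroxy-5-methyl-3-({2,4,6-trihydroxy-3-[(2R)-2-methylbutanoyl]phenyl}methyl)-2H-pyran-2-one F3. NBS then brominates the single remaining aromatic C–H to give 3-({3-bromo-2,4,6-trihydroxy-5-[(2R)-2-methylbutanoyl]phenyl}methyl)-6-ethyl-4-hydroxy-5-methyl-2H-pyran-2-one F4. The heteroannulation of F4 with 6 under the step 3 conditions is then run as the last step and comes back to the route at 14.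

Step 1. What may go wrong: partial racemisation of the α-stereocentre by Lewis-acid-promoted enolisation of the acyl chloride or of the product ketone, which would appear later as diastereomers that are hard to separate. The fallback sets out from 1 and 2 and replaces electrophilic acylation by addition of an aryllithium to an amide. Compound 1 with MOMCl and i-Pr2NEt should give 1,3,5-tris(methoxymethoxy)benzene F5. Compound 2 with 1,1'-carbonyldiimidazole and N,O-dimethylhydroxylamine hydrochloride should give (2R)-N-methoxy-N,2-dimethylbutanamide F6. Ortho-lithiation of F5 (n-BuLi, THF, 0 °C) and addition to F6 at −78 °C should give (2R)-2-methyl-1-[2,4,6-tris(methoxymethoxy)phenyl]butan-1-one F7. Removal of the three acetal groups from F7 (HCl, MeOH, rt) comes back to the route at 4.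

**Further compounds**

F1 | step 3 | (2R)-2-methyl-1-[2,4,6-trihydroxy-3-(prop-2-en-1-yl)phenyl]butan-1-one | C=CCc1c(O)cc(O)c(C(=O)[C@H](C)CC)c1O
F2 | step 3 | methyl (2E)-2-methyl-4-{2,4,6-trihydroxy-3-[(2R)-2-methylbutanoyl]phenyl}but-2-en-1-yl carbonate | COC(=O)OC/C(C)=C/Cc1c(O)cc(O)c(C(=O)[C@H](C)CC)c1O
F3 | step 2 | 6-ethyl-4-hydroxy-5-methyl-3-({2,4,6-trihydroxy-3-[(2R)-2-methylbutanoyl]phenyl}methyl)-2H-pyran-2-one | CC[C@@H](C)C(=O)c1c(O)cc(O)c(Cc2c(O)c(C)c(CC)oc2=O)c1O
F4 | step 2 | 3-({3-bromo-2,4,6-trihydroxy-5-[(2R)-2-methylbutanoyl]phenyl}methyl)-6-ethyl-4-hydroxy-5-methyl-2H-pyran-2-one | CC[C@@H](C)C(=O)c1c(O)c(Br)c(O)c(Cc2c(O)c(C)c(CC)oc2=O)c1O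
F5 | step 1 | 1,3,5-tris(methoxymethoxy)benzene | COCOc1cc(OCOC)cc(OCOC)c1
F6 | step 1 | (2R)-N-methoxy-N,2-dimethylbutanamide | CC[C@@H](C)C(=O)N(C)OC
F7 | step 1 | (2R)-2-methyl-1-[2,4,6-tris(methoxymethoxy)phenyl]butan-1-one | CC[C@@H](C)C(=O)c1c(OCOC)cc(OCOC)cc1OCOC
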